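**Slow supply.** The red flask filled slowly: after 0.625 d the two products together stood at 53.2% of the solid substrate charged, and I read that as a steady feed from the dissolving solid.

| flask | solid substrate | first nucleophile | second nucleophile | remark | time |
|---|---|---|---|---|---|
| red | 28 mM | 22.4 mM | 22.4 mM | the very flask that is asked about, followed so far |  |
| blue | 28 mM | 34 mM | 22.4 mM | run made earlier |  |
| flask | 28 mM | 22.4 mM | 22.4 mM |  | 15 d |

| run | time / d | other capture product / % | target / % |
|---|---|---|---|
| red | 0.625 | 2.9 | 50.3 |
| red | 1.04 | 9.6 | 76.4 |
| red | 1.67 | 17.3 | 78.4 |
| red | 2.50 | 18.3 | 78.2 |
| red | 5.00 | 18.4 | 78.4 |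
| red | 8.00 | 17.9 | 78.8 |
| blue | 0.833 | 2.3 | 72.7 |
| blue | 1.25 | 5.0 | 89.1 |
| blue | 2.50 | 3.4 | 91.1 |
| blue | 4.00 | 3.5 | 92.7 |
| blue | 6.00 | 4.1 | 92.9 |
| blue | 10.0 | 4.3 | 92.3 |

(readings scatter by 0.5 percentage points)

- share of other capture product in other capture product plus target at 2.0 h
- share of other capture product in other capture product plus target at 25 h
- share of other capture product in other capture product plus target at 15 d
- which of other capture product and target there is more of at 15 d

- given per volume of solution although it is solid: solid substrate
- at the start none of the solid substrate is in solution

**What matters.** Late time moves the red share within the scatter of 0.5 percentage points: it read 19.0% at 2.50 d and 18.5% at 8.00 d. Early time matters strongly, for the red share climbed from 5.45% at 0.625 d through 11.2% at 1.04 d. The first nucleophile's charge matters strongly too: the blue run, with 34 mM against 22.4 mM, read a lower share of 4.45% at 10.0 d. The solid substrate's charge is the same in both runs, so they do not test it.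

**The ceiling.** The number to know well is therefore the target's ceiling, 80.0%, the first nucleophile's charge over the solid substrate's charge, since that nucleophile is the limiting reagent and the red target levelled at 78.4%, just below it. At 1.04 d the red target read 76.4%, still below that ceiling. I therefore put the share below 5.45% at 2.0 h, at the reading of 11.2% at 25 h, and at 15 d near 18.5%, beside the 20.0% that the ceiling leaves, with target ahead.

**The check.** The forecast gave 3.7%, 11% and 18.8% with target ahead, holding that “the plateau is flat”. The flask gave 3.54%, 11.6% and 19.1%, with target ahead at 78.4% against 18.5%.

    first nucleophile + intermediate → target (k = 47.0 /M/min)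
    second nucleophile + intermediate → other capture product (k = 1.70 /M/min)
    2 starting material → homo dimer (k = 2.60 × 10⁻⁵ /M/min)
    starting material + target → side product (k = 0.00350 /M/min)
    solid substrate ⇌ starting material, rate k5*(cs5 - [starting material]) while solid is left; crystals form when [starting material] > cs5 (solubility = 14.0 mM, k = 0.00330 /min)
    starting material → intermediate (k = 0.00270 /min)

**What ran.** In this flask, solid substrate dissolved and starting material passed through the intermediate to target while first nucleophile lasted, and first nucleophile stood at 0.147% of its charge at 1.50 d. By then second nucleophile had taken intermediate to other capture product, and this flask held 16.8% of other capture product and 78.3% of target at 1.50 d. In one more flask like it, with 5.6 mM of first nucleophile, the ceiling is 20.0%, and target stood at 19.4% at 15.0 d, with a share of 80.4% against the 80.0% that ceiling leaves.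

(All runs were computed for an exercise.)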